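**Strategy.** Ring A is disconnected at C1–C10 and C3–C4, leaving (S)-carvone as ring B and (Z)-3-bromo-1-iodopropene as the C1–C3 unit. The key step exploits the C4–C5–C10 triad of ring A: C10 is the α′-carbon of the carvone enone and C4 the inner carbon of the isopropenyl group on C5, whose CH2 ends as a geminal methyl. In one flask, enolate alkylation and a 6-exo reductive Heck closure build ring A with both quaternary carbons. Carvone also supplies C7=C8 and C17; C9 is homologated to a Julia sulfone, C17 and C6 are oxidised, and a (13S) aldehyde completes the side chain.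

Key step: step 4

Remark: atoms carry labdane numbers throughout, also in bicyclic intermediates (C11 on C9, C17 on C8, C18/C19 on C4, C20 on C10). Assumed: either C10 epimer of 5 serves, because that centre is erased on enolisation. Assumed: the antipode of the DACH-phenyl ligand that gives the S ether 20 is identified on the first run.

Step 1
Reactants: 1 ethyl (Z)-3-iodoacrylate
Product: 2 (Z)-3-iodoprop-2-en-1-ol
Conditions: i-Bu2AlH (2.2 equiv), CH2Cl2, −78 °C
Reagents that add atoms: none
Why: Low-temperature aluminium hydride reduction of the conjugated ester should give the allylic alcohol without touching the C–I bond or the Z geometry.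

Step 2
Reactants: 2 (Z)-3-iodoprop-2-en-1-ol
Product: 3 (Z)-3-bromo-1-iodoprop-1-ene
Conditions: CBr4, PPh3, CH2Cl2, 0 °C
Reagents that add atoms: carbon tetrabromide, BrC(Br)(Br)Br
Why: Appel bromination of the primary allylic alcohol proceeds by SN2 at carbon, so the Z vinyl iodide geometry is retained.

Step 3
Reactants: 4 (S)-(+)-carvone
Product: 5 (5S,6R)-6-methylcarvone
Conditions: LiN(i-Pr)2, THF, −78 °C; MeI, −78 to 0 °C
Reagents that add atoms: iodomethane, CI
Why: Kinetic deprotonation at the α′-carbon (C10) and methylation of the cross-conjugated enolate installs C20 (enolate alkylation), the new centre being erased again in step 4 while C5 is carried from carvone.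

Step 4
Reactants: 5 (5S,6R)-6-methylcarvone; 3 (Z)-3-bromo-1-iodoprop-1-ene
Product: 7 (5R,10R)-11,12,13,14,15,16-hexanorlabda-2,7-dien-9-one, via vinyl iodide 6 (not isolated)
Conditions: LiN(i-Pr)2, THF/DMPU, −78 °C, then 3, −78 to 0 °C; then in the same flask DMF, Pd(OAc)2 (10 mol %), PPh3, HCO2Na, Et4NCl, 80 °C
Reagents that add atoms: none
Why: Deprotonation of 5 at C10 and SN2 C-alkylation by the allylic bromide of 3 on the face anti to the C5 isopropenyl group forms C1–C10 and sets C10 (C20 cis, C1 trans to C4) by 1,2-induction from the carvone stereocentre, the usual outcome for 6-substituted carvone enolates. Zerovalent palladium then inserts into the C3–I bond of 6 and the alkenyl–Pd adds across the isopropenyl group in a 6-exo-trig carbopalladation that forms C3–C4, closes ring A and leaves a neopentyl C18–Pd without β-hydrogen, which formate reduces to the second C4 methyl. The closest known reaction types are ketone enolate alkylation with a (Z)-3-haloallyl halide and intramolecular reductive Heck cyclisation with hydride capture, here telescoped. C4 is not stereogenic and C5 comes from carvone, so the trans ring fusion follows from the trans C1/C4 relationship fixed in the alkylation. The step needs exo over 7-endo closure and reaction of palladium at the vinyl iodide only: the Z geometry holds Pd syn to C1 so that only a six-membered ring with a cis C2=C3 can form, carbopalladation of 1,1-disubstituted alkenes is exo-selective, and the conjugated C7=C8 is out of reach.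

Step 5
Reactants: 7 (5R,10R)-11,12,13,14,15,16-hexanorlabda-2,7-dien-9-one
Product: 8 (5R,10R)-11,12,13,14,15,16-hexanorlabd-7-en-9-one
Conditions: H2 (1 atm), RhCl(PPh3)3 (5 mol %), toluene/EtOH, rt
Reagents that add atoms: none
Why: Homogeneous hydrogenation with the rhodium chloride–phosphine complex should reduce the cis-disubstituted C2=C3 and leave the trisubstituted, conjugated C7=C8 untouched; no stereocentre is formed.

Step 6
Reactants: 8 (5R,10R)-11,12,13,14,15,16-hexanorlabd-7-en-9-one
Product: 9 (5R,10R)-12,13,14,15,16-pentanorlabda-7,9(11)-diene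
Conditions: Ph3PCH3Br, KOt-Bu, toluene, 90 °C
Reagents that add atoms: methyltriphenylphosphonium bromide, C[P+](c1ccccc1)(c1ccccc1)c1ccccc1.[Br-]
Why: Wittig methylenation of the C9 ketone, which has no α-hydrogen at C8 or C10 so that only reversible γ-deprotonation at C6 can compete, should give the exocyclic C9=C11 alkene under forcing conditions.

Step 7
Reactants: 9 (5R,10R)-12,13,14,15,16-pentanorlabda-7,9(11)-diene
Product: 11 ent-drimenol (5R,9R,10R)-12,13,14,15,16-pentanorlabd-7-en-11-ol, via alkylborane 10 (not isolated)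
Conditions: 9-BBN-H, THF, 0 to 60 °C; then NaOH, H2O2, 0 °C to rt
Reagents that add atoms: 9-borabicyclo[3.3.1]nonane, [BH]1C2CCCC1CCC2 (its boron stays only in 10); hydrogen peroxide, OO
Why: Hydroboration–oxidation puts boron on the terminal C11 of the 1,1-disubstituted alkene in preference to the trisubstituted C7=C8 and delivers H to C9 from the face opposite the axial C20 methyl, which sets C9 with C11 equatorial and cis to C20.

Step 8
Reactants: 11 ent-drimenol
Product: 12 (5R,9R,10R)-11-(1-phenyl-1H-tetrazol-5-ylsulfanyl)-12,13,14,15,16-pentanorlabd-7-ene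
Conditions: PPh3, DIAD, 1-phenyl-1H-tetrazole-5-thiol, THF, 0 °C to rt
Reagents that add atoms: 1-phenyl-1H-tetrazole-5-thiol, Sc1nnnn1-c1ccccc1
Why: Mitsunobu thioetherification of the primary alcohol with the acidic heteroaryl thiol is an SN2 reaction at C11 that touches no stereocentre.

Step 9
Reactants: 12 the C11 tetrazolyl sulfide
Product: 13 (5R,9R,10R)-11-(1-phenyl-1H-tetrazol-5-ylsulfonyl)-12,13,14,15,16-pentanorlabd-7-ene
Conditions: (NH4)6Mo7O24·4H2O (10 mol %), 30% H2O2, EtOH, 0 °C to rt
Reagents that add atoms: hydrogen peroxide, OO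
Why: Molybdate-catalysed peroxide oxidation of sulfide to sulfone is chemoselective for sulfur over the trisubstituted alkene.

Step 10
Reactants: 13 the C11 tetrazolyl sulfone
Product: 14 (5R,9S,10R)-11-(1-phenyl-1H-tetrazol-5-ylsulfonyl)-12,13,14,15,16-pentanorlabd-7-en-17-ol
Conditions: SeO2 (0.5 equiv), t-BuOOH, CH2Cl2, rt
Reagents that add atoms: selenium dioxide, O=[Se]=O; tert-butyl hydroperoxide, CC(C)(C)OO
Why: Selenium dioxide allylic oxidation (ene reaction, then 2,3-sigmatropic shift) attacks the more substituted alkene terminus C8 at its methyl group, which is favoured over the hindered methine C9 and lies trans to C6, giving the C17 alcohol.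

Step 11
Reactants: 14 the C17 allylic alcohol
Product: 15 (5R,9S,10R)-17-acetoxy-11-(1-phenyl-1H-tetrazol-5-ylsulfonyl)-12,13,14,15,16-pentanorlabd-7-ene
Conditions: Ac2O, pyridine, DMAP (cat.), CH2Cl2, rt
Reagents that add atoms: acetic anhydride, CC(=O)OC(C)=O
Why: DMAP-catalysed acyl transfer to the primary allylic alcohol installs the first acetate of the target.

Step 12
Reactants: 15 the C17 acetate
Product: 16 (5R,9S,10R)-17-acetoxy-11-(1-phenyl-1H-tetrazol-5-ylsulfonyl)-12,13,14,15,16-pentanorlabd-7-en-6-one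
Conditions: CrO3, 3,5-dimethylpyrazole, CH2Cl2, −20 °C
Reagents that add atoms: chromium trioxide, O=[Cr](=O)=O
Why: Chromium trioxide–pyrazole allylic oxidation should convert the only allylic methylene (C6) into the ketone with C7=C8 staying in place as the enone, C5 keeping the thermodynamically preferred trans fusion.

Step 13
Reactants: 16 the 7-en-6-one
Product: 17 (5R,6S,9S,10R)-17-acetoxy-11-(1-phenyl-1H-tetrazol-5-ylsulfonyl)-12,13,14,15,16-pentanorlabd-7-en-6-ol
Conditions: NaBH4, CeCl3·7H2O, MeOH, −40 to 0 °C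
Reagents that add atoms: none
Why: Luche 1,2-reduction delivers hydride to C6 from the face opposite the 1,3-related axial methyls (C20 and the axial C4 methyl), so the hydroxyl should end axial and cis to C20 (6S) while the allylic acetate survives.

Step 14
Reactants: 17 the axial C6 alcohol
Product: 18 (5R,6S,9S,10R)-6,17-diacetoxy-11-(1-phenyl-1H-tetrazol-5-ylsulfonyl)-12,13,14,15,16-pentanorlabd-7-ene
Conditions: Ac2O, Et3N, DMAP, CH2Cl2, 40 °C
Reagents that add atoms: acetic anhydride, CC(=O)OC(C)=O
Why: DMAP-catalysed acetylation with warming acylates the hindered axial alcohol with retention at C6.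

Step 15
Reactants: 19 racemic 2-methyl-2-vinyloxirane
Product: 20 (S)-2-[(4-methoxybenzyl)oxy]-2-methylbut-3-en-1-ol
Conditions: 4-methoxybenzyl alcohol, Pd2(dba)3·CHCl3 (1 mol %), DACH-phenyl bis(2-diphenylphosphinobenzamide) ligand (3 mol %, antipode giving the S ether), Et3B (1 mol %), CH2Cl2, rt
Reagents that add atoms: 4-methoxybenzyl alcohol, COc1ccc(CO)cc1
Why: Palladium-catalysed dynamic kinetic asymmetric allylic etherification ionises both epoxide enantiomers to interconverting π-allyl complexes, the boron-bound alkoxide steers the alcohol to the tertiary terminus, and the chiral ligand sets the future C13 centre (S).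

Step 16
Reactants: 20 (S)-2-[(4-methoxybenzyl)oxy]-2-methylbut-3-en-1-ol
Product: 21 (S)-2-[(4-methoxybenzyl)oxy]-2-methylbut-3-enal
Conditions: Dess–Martin periodinane, NaHCO3, CH2Cl2, 0 °C to rt
Reagents that add atoms: none
Why: Dess–Martin oxidation of the primary alcohol gives the aldehyde, whose α-carbon is quaternary and cannot epimerise.

Step 17
Reactants: 18 the diacetoxy sulfone; 21 (S)-2-[(4-methoxybenzyl)oxy]-2-methylbut-3-enal
Product: 22 (5R,6S,9S,10S,11E,13S)-6,17-diacetoxy-13-[(4-methoxybenzyl)oxy]labda-7,11,14-triene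
Conditions: KN(SiMe3)2, DME, −60 °C to rt (base added to the mixture of 18 and 21)
Reagents that add atoms: none
Why: Julia–Kocienski olefination: the metallated tetrazolyl sulfone adds to the non-enolisable aldehyde, and Smiles rearrangement with loss of SO2 and tetrazolone should give the E C11=C12 alkene (the usual preference with potassium in DME), C9 and C13 being untouched; adding the base last at low temperature keeps the carbanion concentration low, so that capture by the aldehyde should outrun attack on the acetates.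

Step 18
Reactants: 22 the 13-O-(4-methoxybenzyl) ether
Product: 23 CNP0103498.1, (5R,6S,9S,10S,11E,13S)-6,17-diacetoxylabda-7,11,14-trien-13-ol
Conditions: DDQ, CH2Cl2/pH 7 buffer, 0 °C
Reagents that add atoms: none
Why: Oxidative cleavage of the electron-rich benzyl ether (hydride abstraction, hydrolysis of the oxocarbenium ion) should free the tertiary C13 alcohol with its own oxygen, leaving acetates and alkenes intact.

**Compound list**

1 | ethyl (Z)-3-iodoacrylate | CCOC(=O)/C=C\I | starting material
2 | (Z)-3-iodoprop-2-en-1-ol | OC/C=C\I | intermediate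
3 | (Z)-3-bromo-1-iodoprop-1-ene | BrC/C=C\I | intermediate
4 | (S)-(+)-carvone, (5S)-2-methyl-5-(prop-1-en-2-yl)cyclohex-2-en-1-one | CC1=CC[C@@H](CC1=O)C(C)=C | starting material
5 | (5S,6R)-6-methylcarvone, (5S,6R)-2,6-dimethyl-5-(prop-1-en-2-yl)cyclohex-2-en-1-one (methyl trans to isopropenyl) | CC1=CC[C@H](C(C)=C)[C@@H](C)C1=O | intermediate
6 | (5R,6R)-6-[(2Z)-3-iodoprop-2-en-1-yl]-2,6-dimethyl-5-(prop-1-en-2-yl)cyclohex-2-en-1-one (iodoallyl trans to isopropenyl; not isolated) | CC1=CC[C@H](C(C)=C)[C@@](C)(C/C=C\I)C1=O | intermediate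
7 | (5R,10R)-11,12,13,14,15,16-hexanorlabda-2,7-dien-9-one, (4aR,8aR)-2,5,5,8a-tetramethyl-4a,5,8,8a-tetrahydronaphthalen-1(4H)-one | CC1=CC[C@@H]2C(C)(C)C=CC[C@@]2(C)C1=O | intermediate
8 | (5R,10R)-11,12,13,14,15,16-hexanorlabd-7-en-9-one, (4aR,8aR)-2,5,5,8a-tetramethyl-4a,5,6,7,8,8a-hexahydronaphthalen-1(4H)-one | CC1=CC[C@@H]2C(C)(C)CCC[C@@]2(C)C1=O | intermediate
9 | (5R,10R)-12,13,14,15,16-pentanorlabda-7,9(11)-diene (ent-drima-7,9(11)-diene) | C=C1C(C)=CC[C@@H]2C(C)(C)CCC[C@@]12C | intermediate
10 | 9-BBN adduct of 9 at C11, C9–H trans and C11 cis to C20 as in 11 (not isolated) | C(B3C4CCCC3CCC4)[C@@H]1C(C)=CC[C@@H]2C(C)(C)CCC[C@@]12C | intermediate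
11 | ent-drimenol, (5R,9R,10R)-12,13,14,15,16-pentanorlabd-7-en-11-ol | OC[C@@H]1C(C)=CC[C@@H]2C(C)(C)CCC[C@@]12C | intermediate
12 | (5R,9R,10R)-11-(1-phenyl-1H-tetrazol-5-ylsulfanyl)-12,13,14,15,16-pentanorlabd-7-ene | S(C[C@@H]1C(C)=CC[C@@H]2C(C)(C)CCC[C@@]12C)c1nnnn1-c1ccccc1 | intermediate
13 | (5R,9R,10R)-11-(1-phenyl-1H-tetrazol-5-ylsulfonyl)-12,13,14,15,16-pentanorlabd-7-ene | O=S(=O)(C[C@@H]1C(C)=CC[C@@H]2C(C)(C)CCC[C@@]12C)c1nnnn1-c1ccccc1 | intermediate
14 | (5R,9S,10R)-11-(1-phenyl-1H-tetrazol-5-ylsulfonyl)-12,13,14,15,16-pentanorlabd-7-en-17-ol | O=S(=O)(C[C@@H]1C(CO)=CC[C@@H]2C(C)(C)CCC[C@@]12C)c1nnnn1-c1ccccc1 | intermediate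
15 | (5R,9S,10R)-17-acetoxy-11-(1-phenyl-1H-tetrazol-5-ylsulfonyl)-12,13,14,15,16-pentanorlabd-7-ene | O=S(=O)(C[C@@H]1C(COC(C)=O)=CC[C@@H]2C(C)(C)CCC[C@@]12C)c1nnnn1-c1ccccc1 | intermediate
16 | (5R,9S,10R)-17-acetoxy-11-(1-phenyl-1H-tetrazol-5-ylsulfonyl)-12,13,14,15,16-pentanorlabd-7-en-6-one | O=S(=O)(C[C@@H]1C(COC(C)=O)=CC(=O)[C@@H]2C(C)(C)CCC[C@@]12C)c1nnnn1-c1ccccc1 | intermediate
17 | (5R,6S,9S,10R)-17-acetoxy-11-(1-phenyl-1H-tetrazol-5-ylsulfonyl)-12,13,14,15,16-pentanorlabd-7-en-6-ol (6-OH axial, cis to C20) | O=S(=O)(C[C@@H]1C(COC(C)=O)=C[C@H](O)[C@@H]2C(C)(C)CCC[C@@]12C)c1nnnn1-c1ccccc1 | intermediate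
18 | (5R,6S,9S,10R)-6,17-diacetoxy-11-(1-phenyl-1H-tetrazol-5-ylsulfonyl)-12,13,14,15,16-pentanorlabd-7-ene | O=S(=O)(C[C@@H]1C(COC(C)=O)=C[C@H](OC(C)=O)[C@@H]2C(C)(C)CCC[C@@]12C)c1nnnn1-c1ccccc1 | intermediate
19 | racemic 2-methyl-2-vinyloxirane (isoprene monoxide) | CC1(C=C)CO1 | starting material
20 | (S)-2-[(4-methoxybenzyl)oxy]-2-methylbut-3-en-1-ol | C=C[C@](C)(OCc1ccc(OC)cc1)CO | intermediate
21 | (S)-2-[(4-methoxybenzyl)oxy]-2-methylbut-3-enal | C=C[C@](C)(OCc1ccc(OC)cc1)C=O | intermediate
22 | (5R,6S,9S,10S,11E,13S)-6,17-diacetoxy-13-[(4-methoxybenzyl)oxy]labda-7,11,14-triene | C=C[C@](C)(OCc1ccc(OC)cc1)/C=C/[C@@H]1C(COC(C)=O)=C[C@H](OC(C)=O)[C@@H]2C(C)(C)CCC[C@@]12C | intermediate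
23 | CNP0103498.1, (5R,6S,9S,10S,11E,13S)-6,17-diacetoxylabda-7,11,14-trien-13-ol (ent-labdane series) | C=C[C@](C)(O)/C=C/[C@@H]1C(COC(C)=O)=C[C@H](OC(C)=O)[C@@H]2C(C)(C)CCC[C@@]12C | target

**Step count.** Total: 18 steps. Longest linear sequence: 15 steps (steps 1, 2, 4–14, 17 and 18, from ethyl (Z)-3-iodoacrylate). The carvone branch (step 3) joins at step 4 and the aldehyde branch (steps 15 and 16) joins at step 17.

**Steps most likely to fail**

Step 4. The alkylation may show incomplete facial control at C10, the vinyl iodide may be reduced by formate before it cyclises, the neopentyl palladium intermediate may add to the new C2=C3 alkene before formate captures it, or the amine and lithium salts carried over may slow the palladium catalyst. The fallback sets out from 5 and returns at 8. The enolate of 5 (LiN(i-Pr)2, THF/DMPU) is alkylated with excess 1,3-diiodopropane to give, after isolation, (5R,6R)-6-(3-iodopropyl)-6-methylcarvone F1. Ring A is then closed by a hydrogen-atom-transfer/nickel dual-catalysed Markovnikov hydroalkylation (Mn(dpm)3, Ni(acac)2, PhSiH3, K2CO3, hexafluoroisopropanol/1,2-dichloroethane): H-atom transfer to the CH2 of the electron-rich isopropenyl group, which should be preferred over the conjugated trisubstituted alkene, gives the tertiary C4 radical, which nickel couples with the primary C3 iodide. This delivers 8 directly and makes step 5 unnecessary.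

Step 12. C–H abstraction may be slow on the acetoxymethyl-substituted alkene, oxidation may compete at the tertiary allylic C9–H, or the acetate may be over-oxidised. The fallback sets out from 13 and returns at 18; it oxidises C6 first, while the alkene still carries the electron-releasing methyl. CrO3/3,5-dimethylpyrazole gives (5R,9R,10R)-11-(1-phenyl-1H-tetrazol-5-ylsulfonyl)-12,13,14,15,16-pentanorlabd-7-en-6-one F2. SeO2 in refluxing dioxane then oxidises the γ-methyl of the enone to (5R,9S,10R)-6-oxo-11-(1-phenyl-1H-tetrazol-5-ylsulfonyl)-12,13,14,15,16-pentanorlabd-7-en-17-al F3. NaBH4/CeCl3·7H2O reduces both carbonyls to (5R,6S,9S,10R)-11-(1-phenyl-1H-tetrazol-5-ylsulfonyl)-12,13,14,15,16-pentanorlabd-7-ene-6,17-diol F4, and double acetylation (Ac2O, DMAP) gives 18.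

Step 6. Ylide addition to the ketone, flanked by the quaternary C10 and the methyl-bearing C8, may be too slow, with deconjugation or decomposition taking over at the temperature needed. The fallback sets out from 8 and returns at 11, replacing steps 6 and 7. Corey–Chaykovsky epoxidation (Me3SI, n-BuLi, THF), with the ylide attacking anti to C20, gives the (5R,9R,10R)-9,11-epoxide F5. Meinwald rearrangement with MgBr2·OEt2 (1,2-hydride shift) gives ent-drimenal, (5R,9R,10R)-12,13,14,15,16-pentanorlabd-7-en-11-al F6, whose C9 settles with the formyl group equatorial. NaBH4 in MeOH at 0 °C reduces it to 11.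

Further compounds
F1 | step 4 | (5R,6R)-6-(3-iodopropyl)-2,6-dimethyl-5-(prop-1-en-2-yl)cyclohex-2-en-1-one | CC1=CC[C@H](C(C)=C)[C@@](C)(CCCI)C1=O
F2 | step 12 | (5R,9R,10R)-11-(1-phenyl-1H-tetrazol-5-ylsulfonyl)-12,13,14,15,16-pentanorlabd-7-en-6-one | O=S(=O)(C[C@@H]1C(C)=CC(=O)[C@@H]2C(C)(C)CCC[C@@]12C)c1nnnn1-c1ccccc1
F3 | step 12 | (5R,9S,10R)-6-oxo-11-(1-phenyl-1H-tetrazol-5-ylsulfonyl)-12,13,14,15,16-pentanorlabd-7-en-17-al | O=S(=O)(C[C@@H]1C(C=O)=CC(=O)[C@@H]2C(C)(C)CCC[C@@]12C)c1nnnn1-c1ccccc1
F4 | step 12 | (5R,6S,9S,10R)-11-(1-phenyl-1H-tetrazol-5-ylsulfonyl)-12,13,14,15,16-pentanorlabd-7-ene-6,17-diol | O=S(=O)(C[C@@H]1C(CO)=C[C@H](O)[C@@H]2C(C)(C)CCC[C@@]12C)c1nnnn1-c1ccccc1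
F5 | step 6 | (5R,9R,10R)-9,11-epoxy-12,13,14,15,16-pentanorlabd-7-ene (spiro-oxirane at C9, oxygen cis to C20) | C1O[C@@]12C(C)=CC[C@@H]3C(C)(C)CCC[C@@]23C
F6 | step 6 | ent-drimenal, (5R,9R,10R)-12,13,14,15,16-pentanorlabd-7-en-11-al | O=C[C@@H]1C(C)=CC[C@@H]2C(C)(C)CCC[C@@]12C
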